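**Plan**
1. Retrosynthesis: the C7 acetate is traced back (Baeyer–Villiger, then Wacker) to a C7 vinyl group. The macrocycle is then cut at C7–C8, at C13–C14 (Negishi), at C1–C2 with the lactone C–O bond (allylation–lactonisation), and at the two C–O bonds of the dioxane.
2. Enabling feature: C8 is the methyl-bearing carbon of the 1,2-dioxane ring that is bonded to the O–O unit, so it sits at the ketal oxidation level. Its 3-methoxy derivative ionises to an endocyclic peroxycarbenium ion. C7 is delivered as the γ-carbon of an allylsilane, whose vinyl residue is a latent acetate.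
3. Forward order: East chain C2–C7 with the allylsilane (from geranyl acetate), then the cis-α-methylene lactone (C1, C2) and its bromide. West fragment C8–C13 as a 3-methoxy-1,2-dioxane carrying a (Z)-iodoalkene. Negishi union, closure of the 14-membered ring onto the pre-formed dioxane, then vinyl → acetyl → acetate.
4. Stereochemistry: 3E from geranyl acetate and 12Z from anti-carbomagnesiation. C1/C2 from a chiral chromium catalyst (syn addition gives the cis-lactone). C11 from a Ti–TADDOLate alkylation followed by SN2 inversion. C8 and C7 from the ring closure (axial attack cis to C12, tether-controlled face at C7). The Baeyer–Villiger step proceeds with retention.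

Key step: step 15

Remark: positions are named with cembrane numbering (C1/C2 = lactone ring-fusion carbons, C2 bearing the lactone oxygen; C7 = acetoxy carbon; C8 and C11 = peroxide-bearing carbons; C15, C16, C17 = lactone α-carbon, carbonyl and exocyclic methylene).
Remark: the methoxy-bearing ketal carbon of 21, 22 and 24 is an epimeric mixture (written without a stereo mark); both epimers give the same cation in step 15.
Remark: the sense of induction of the chiral titanium catalyst is assigned by analogy; the antipodal ligand is taken if a model reaction shows the opposite sense. For the chromium catalyst, whichever ligand enantiomer gives the drawn sense in a model reaction is taken.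

**Step 1**
Reactants: 1 geranyl acetate
Product: 2 (2E)-3-methyl-6-oxohex-2-en-1-yl acetate
Conditions: O3 (1 equiv, indicator end point), CH2Cl2, −78 °C; then Me2S
Reagents that add atoms: ozone, [O-][O+]=O
Why: chemoselective ozonolysis with reductive work-up, because the electron-rich 6,7-alkene reacts well before the 2,3-alkene, which is deactivated by the allylic acetate and keeps its E geometry.

**Step 2**
Reactants: 2 (2E)-3-methyl-6-oxohex-2-en-1-yl acetate
Product: 3 (2E,6Z)-3-methyl-8-(trimethylsilyl)octa-2,6-dien-1-yl acetate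
Conditions: Ph3PCH3Br, n-BuLi, THF, 0 °C; Me3SiCH2I; n-BuLi, −78 °C; then 2, −78 °C → rt
Reagents that add atoms: methyltriphenylphosphonium bromide, C[P+](c1ccccc1)(c1ccccc1)c1ccccc1.[Br-]; (iodomethyl)trimethylsilane, C[Si](C)(C)CI
Why: Wittig reaction of the non-stabilised β-silyl ylide, built in the flask by alkylating methylenetriphenylphosphorane, should give the allylsilane with the Z geometry usual for such ylides, the acetate being far less electrophilic than the aldehyde at −78 °C.

**Step 3**
Reactants: 3 (2E,6Z)-3-methyl-8-(trimethylsilyl)octa-2,6-dien-1-yl acetate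
Product: 4 (2E,6Z)-3-methyl-8-(trimethylsilyl)octa-2,6-dien-1-ol
Conditions: K2CO3 (cat.), MeOH, 0 °C → rt
Reagents that add atoms: none
Why: base-catalysed transesterification (methanolysis) frees the allylic alcohol without touching the allylsilane.

**Step 4**
Reactants: 4 (2E,6Z)-3-methyl-8-(trimethylsilyl)octa-2,6-dien-1-ol
Product: 5 (2E,6Z)-3-methyl-8-(trimethylsilyl)octa-2,6-dienal
Conditions: MnO2, CH2Cl2, rt
Reagents that add atoms: none
Why: MnO2 oxidises allylic alcohols selectively to enals without E/Z isomerisation and leaves the allylsilane alone.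

**Step 5**
Reactants: 6 2-[(tert-butyldimethylsilyl)oxy]acetaldehyde; 7 methyl acrylate
Product: 8 methyl 4-[(tert-butyldimethylsilyl)oxy]-3-hydroxy-2-methylidenebutanoate (racemic)
Conditions: DABCO (0.3 equiv), neat, rt
Reagents that add atoms: none
Why: Morita–Baylis–Hillman reaction; the racemic carbinol centre is destroyed in step 6.

**Step 6**
Reactants: 8 methyl 4-[(tert-butyldimethylsilyl)oxy]-3-hydroxy-2-methylidenebutanoate
Product: 9 methyl (2Z)-2-(bromomethyl)-4-[(tert-butyldimethylsilyl)oxy]but-2-enoate
Conditions: NBS, Me2S, CH2Cl2, 0 °C → rt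
Reagents that add atoms: N-bromosuccinimide, O=C1CCC(=O)N1Br
Why: Corey–Kim-type activation of the alcohol followed by SN2′ attack of bromide gives the rearranged, thermodynamically favoured (Z)-2-(bromomethyl)alk-2-enoate.

**Step 7**
Reactants: 5 (2E,6Z)-3-methyl-8-(trimethylsilyl)octa-2,6-dienal; 9 methyl (2Z)-2-(bromomethyl)-4-[(tert-butyldimethylsilyl)oxy]but-2-enoate
Product: 11 (4R,5S)-4-{[(tert-butyldimethylsilyl)oxy]methyl}-3-methylidene-5-[(1E,5Z)-2-methyl-7-(trimethylsilyl)hepta-1,5-dien-1-yl]oxolan-2-one (cis-lactone), via trimethylsilyl ether adduct 10 (not isolated)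
Conditions: CrCl2 (10 mol %), C2-symmetric 3,6-di-tert-butyl-1,8-bis(4-isopropyl-4,5-dihydrooxazol-2-yl)-9H-carbazole (12 mol %, the enantiomer that delivers the (4R,5S)-lactone), i-Pr2NEt (30 mol %), Mn powder, Me3SiCl, THF, rt; then 1 M HCl, THF, 0 °C
Reagents that add atoms: none
Why: catalytic asymmetric Nozaki–Hiyama–Kishi 2-(alkoxycarbonyl)allylation, in which the (Z)-allylchromium reacts at its γ-carbon through a chair transition state to give the syn adduct (hence the cis-lactone after acid-induced lactonisation) while the chiral ligand on divalent/trivalent chromium selects the aldehyde face and so sets C1 and C2.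

**Step 8**
Reactants: 11 the silyl-protected cis-lactone
Product: 12 (4S,5S)-4-(bromomethyl)-3-methylidene-5-[(1E,5Z)-2-methyl-7-(trimethylsilyl)hepta-1,5-dien-1-yl]oxolan-2-one
Conditions: Ph3PBr2, CH2Cl2, 0 °C → rt
Reagents that add atoms: triphenylphosphine dibromide, BrP(Br)(c1ccccc1)(c1ccccc1)c1ccccc1
Why: triphenylphosphine dibromide converts a primary silyl ether directly into the bromide (SN2 on the oxyphosphonium), so no free alcohol appears that could translactonise, and no stereocentre is touched (the descriptor change at C4 is only a priority change).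

**Step 9**
Reactants: 13 prop-2-yn-1-ol
Product: 14 (2Z)-3-iodo-2-methylprop-2-en-1-ol
Conditions: MeMgBr (2.5 equiv), CuI (10 mol %), Et2O, −10 °C → rt; then I2, −78 → 0 °C
Reagents that add atoms: methylmagnesium bromide, C[Mg]Br; iodine, II
Why: copper-catalysed anti-carbomagnesiation of the propargylic alkoxide through a five-membered magnesium chelate, then iodinolysis with retention, fixes the Z geometry (iodine cis to CH2OH).

**Step 10**
Reactants: 14 (2Z)-3-iodo-2-methylprop-2-en-1-ol
Product: 15 (2Z)-3-iodo-2-methylprop-2-enal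
Conditions: MnO2, CH2Cl2, rt; used directly
Reagents that add atoms: none
Why: MnO2 oxidation of the allylic alcohol is neutral and should preserve the Z-iodoalkene.

**Step 11**
Reactants: 15 (2Z)-3-iodo-2-methylprop-2-enal; 16 4-bromo-2-methylbut-1-ene
Product: 19 (1Z,3S)-1-iodo-2,6-dimethylhepta-1,6-dien-3-ol, via Grignard reagent 17 (not isolated), via dialkylzinc 18 (not isolated)
Conditions: 16, Mg, Et2O; ZnCl2, then 1,4-dioxane (salts filtered off); Ti(OiPr)4 (1.2 equiv), (4R,5R)-TADDOL–Ti(OiPr)2 (0.2 equiv), toluene, −25 °C, then 15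
Reagents that add atoms: none
Why: Ti–TADDOLate-catalysed enantioselective addition of a dialkylzinc (made from the Grignard reagent by transmetallation) to the enal, where the (R,R)-ligand should direct Si-face attack and give the S carbinol at C11.

**Step 12**
Reactants: 19 (1Z,3S)-1-iodo-2,6-dimethylhepta-1,6-dien-3-ol
Product: 20 (1Z,3S)-1-iodo-2,6-dimethylhepta-1,6-dien-3-yl methanesulfonate
Conditions: MsCl, Et3N, CH2Cl2, −20 °C
Reagents that add atoms: methanesulfonyl chloride, CS(=O)(=O)Cl
Why: sulfonylation with retention; the β-iodine on the alkene makes this allylic mesylate less prone to ionise than an ordinary one.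

**Step 13**
Reactants: 20 (1Z,3S)-1-iodo-2,6-dimethylhepta-1,6-dien-3-yl methanesulfonate
Product: 22 (6R)-6-[(1Z)-1-iodoprop-1-en-2-yl]-3-methoxy-3-methyl-1,2-dioxane (epimers at C3), via hydroperoxy ketal 21 (not isolated)
Conditions: O3, CH2Cl2/MeOH, −78 °C (indicator end point), N2 purge; then KOtBu, 18-crown-6, THF, 0 °C
Reagents that add atoms: ozone, [O-][O+]=O; methanol, CO
Why: Criegee ozonolysis of the 1,1-disubstituted alkene in methanol traps the carbonyl oxide as the methoxy hydroperoxide (the electron-poor iodoalkene reacts more slowly), and base then closes the dioxane by 6-exo-tet SN2 alkylation of the hydroperoxy ketal with inversion at C11 (S mesylate → 6R).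

**Step 14**
Reactants: 12 the bromomethyl lactone; 22 the iodoalkenyl methoxydioxane
Product: 24 (4S,5S)-4-{(2Z)-3-[(6R)-3-methoxy-3-methyl-1,2-dioxan-6-yl]but-2-en-1-yl}-3-methylidene-5-[(1E,5Z)-2-methyl-7-(trimethylsilyl)hepta-1,5-dien-1-yl]oxolan-2-one, via alkylzinc bromide 23 (not isolated)
Conditions: 12, Zn dust, LiCl, THF, 40 °C; then 22, Pd2(dba)3 (2.5 mol %), tri(2-furyl)phosphine (10 mol %), THF/NMP, rt
Reagents that add atoms: none
Why: Negishi sp3–sp2 coupling, in which oxidative addition of zerovalent palladium to the alkenyl iodide is fast at rt and retains the Z geometry, alkylzinc halides tolerate lactone, allylsilane and dialkyl peroxide, and the weakly donating phosphine limits attack on the O–O bond and on the allylic lactone.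

**Step 15**
Reactants: 24 the seco allylsilane–methoxydioxane
Product: 25 (1S,2S,3E,7R,8S,11R,12Z)-7-ethenyl-8,11-epidioxycembra-3,12,15(17)-trien-16,2-olide
Conditions: Me3SiOTf (1.1 equiv), 2,6-di-tert-butyl-4-methylpyridine (0.3 equiv), CH2Cl2, −78 °C, 24 added over 8 h (final 0.5 mM); Et3N quench
Reagents that add atoms: none
Why: Proposed new method: Me3SiOTf ionises the 3-methoxy ketal of the 1,2-dioxane to an endocyclic peroxycarbenium ion (O–O–C8+), which is attacked at C8 by the γ-carbon (C7) of the tethered allylsilane in an anti SE2′ process; loss of the silyl group leaves the C7 vinyl group and regenerates Me3SiOTf. The closest known reactions are the Lewis-acid-mediated intermolecular additions of allyltrimethylsilane and silyl enol ethers to 3-alkoxy-1,2-dioxolanes and -dioxanes, and oxocarbenium (Prins- or Hosomi–Sakurai-type) macrocyclisations of ordinary acetals, which are merged here. The 14-membered carbocycle closes in a 14-exo-trig mode with respect to the allylsilane C=C (C7 in the ring, the two vinyl carbons outside) onto the endocyclic C=O+ of the six-membered cation, so that the pre-formed dioxane becomes the 8,11-epidioxy bridge of the bicyclic core. C8 is set by the stereoelectronically preferred axial attack on the half-chair cation that keeps the C11 alkenyl group pseudo-equatorial, reinforced by the tether that issues from that same substituent, so C7 enters cis to C12; C7 is set by an antiperiplanar open transition state in which chain carbon C6 lies over the ring CH2 (C9) and H7 faces the C8 methyl, the arrangement that lets the ten-atom tether reach C11. The step needs chemoselective ionisation (the ketal ionises at −78 °C well before the allylic lactone C–O or the allylic peroxide C–O bond), site selectivity (the allylsilane is far more nucleophilic than the two trisubstituted alkenes, both deactivated by allylic oxygen, and a nine-membered conjugate addition to the methylene lactone is disfavoured) and ring closure over oligomerisation (slow addition, high dilution).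

**Step 16**
Reactants: 25 the 7-ethenyl macrocycle
Product: 26 (1S,2S,3E,7S,8S,11R,12Z)-7-acetyl-8,11-epidioxycembra-3,12,15(17)-trien-16,2-olide
Conditions: Pd(Quinox)Cl2 [PdCl2 complex of 2-(4,5-dihydrooxazol-2-yl)quinoline] (5 mol %), AgSbF6 (12 mol %), aq. t-BuOOH, CH2Cl2, 0 °C → rt
Reagents that add atoms: tert-butyl hydroperoxide, CC(C)(C)OO
Why: Wacker-type oxidation by divalent palladium, in which only the monosubstituted vinyl group is oxidised (Markovnikov) to the methyl ketone; the copper-free, peroxide-mediated variant avoids copper salts that would cleave the O–O bond, and the non-basic medium leaves the now enolisable C7 configuration intact.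

**Step 17**
Reactants: 26 the 7-acetyl macrocycle
Product: 27 CNP0238885.10, (1S,2S,3E,7S,8S,11R,12Z)-7-acetoxy-8,11-epidioxycembra-3,12,15(17)-trien-16,2-olide
Conditions: (Me3SiO)2, SnCl4 (0.3 equiv), trans-cyclohexane-1,2-diamine (0.3 equiv), 4 Å MS, CH2Cl2, −20 → 0 °C
Reagents that add atoms: bis(trimethylsilyl) peroxide, C[Si](C)(C)OO[Si](C)(C)C
Why: Baeyer–Villiger oxidation with bis(trimethylsilyl) peroxide, a reagent that oxidises ketones without epoxidising C=C bonds; the secondary C7 migrates in preference to methyl with retention, turning the acetyl group into the C7 acetate.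

**Compound list**
1 | geranyl acetate | CC(C)=CCC/C(C)=C/COC(C)=O | starting material
2 | (2E)-3-methyl-6-oxohex-2-en-1-yl acetate | O=CCC/C(C)=C/COC(C)=O | intermediate
3 | (2E,6Z)-3-methyl-8-(trimethylsilyl)octa-2,6-dien-1-yl acetate | C[Si](C)(C)C/C=C\CC/C(C)=C/COC(C)=O | intermediate
4 | (2E,6Z)-3-methyl-8-(trimethylsilyl)octa-2,6-dien-1-ol | C[Si](C)(C)C/C=C\CC/C(C)=C/CO | intermediate
5 | (2E,6Z)-3-methyl-8-(trimethylsilyl)octa-2,6-dienal | C[Si](C)(C)C/C=C\CC/C(C)=C/C=O | intermediate
6 | 2-[(tert-butyldimethylsilyl)oxy]acetaldehyde | O=CCO[Si](C)(C)C(C)(C)C | starting material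
7 | methyl acrylate | C=CC(=O)OC | starting material
8 | methyl 4-[(tert-butyldimethylsilyl)oxy]-3-hydroxy-2-methylidenebutanoate (racemic) | C=C(C(=O)OC)C(O)CO[Si](C)(C)C(C)(C)C | intermediate
9 | methyl (2Z)-2-(bromomethyl)-4-[(tert-butyldimethylsilyl)oxy]but-2-enoate | BrC/C(C(=O)OC)=C\CO[Si](C)(C)C(C)(C)C | intermediate
10 | methyl (3R,4S,5E,9Z)-3-{[(tert-butyldimethylsilyl)oxy]methyl}-6-methyl-2-methylidene-11-(trimethylsilyl)-4-[(trimethylsilyl)oxy]undeca-5,9-dienoate | C=C(C(=O)OC)[C@H](CO[Si](C)(C)C(C)(C)C)[C@@H](O[Si](C)(C)C)/C=C(\C)CC/C=C\C[Si](C)(C)C | intermediate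
11 | (4R,5S)-4-{[(tert-butyldimethylsilyl)oxy]methyl}-3-methylidene-5-[(1E,5Z)-2-methyl-7-(trimethylsilyl)hepta-1,5-dien-1-yl]oxolan-2-one | C=C1C(=O)O[C@@H](/C=C(\C)CC/C=C\C[Si](C)(C)C)[C@H]1CO[Si](C)(C)C(C)(C)C | intermediate
12 | (4S,5S)-4-(bromomethyl)-3-methylidene-5-[(1E,5Z)-2-methyl-7-(trimethylsilyl)hepta-1,5-dien-1-yl]oxolan-2-one | C=C1C(=O)O[C@@H](/C=C(\C)CC/C=C\C[Si](C)(C)C)[C@H]1CBr | intermediate
13 | prop-2-yn-1-ol | C#CCO | starting material
14 | (2Z)-3-iodo-2-methylprop-2-en-1-ol | I/C=C(/C)CO | intermediate
15 | (2Z)-3-iodo-2-methylprop-2-enal | I/C=C(/C)C=O | intermediate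
16 | 4-bromo-2-methylbut-1-ene | C=C(C)CCBr | starting material
17 | (3-methylbut-3-en-1-yl)magnesium bromide | C=C(C)CC[Mg]Br | intermediate
18 | bis(3-methylbut-3-en-1-yl)zinc | C=C(C)CC[Zn]CCC(C)=C | intermediate
19 | (1Z,3S)-1-iodo-2,6-dimethylhepta-1,6-dien-3-ol | I/C=C(/C)[C@@H](O)CCC(C)=C | intermediate
20 | (1Z,3S)-1-iodo-2,6-dimethylhepta-1,6-dien-3-yl methanesulfonate | I/C=C(/C)[C@@H](OS(C)(=O)=O)CCC(C)=C | intermediate
21 | (1Z,3S)-6-hydroperoxy-1-iodo-6-methoxy-2-methylhept-1-en-3-yl methanesulfonate (ketal epimers) | I/C=C(/C)[C@@H](OS(C)(=O)=O)CCC(C)(OC)OO | intermediate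
22 | (6R)-6-[(1Z)-1-iodoprop-1-en-2-yl]-3-methoxy-3-methyl-1,2-dioxane (epimers at C3) | I/C=C(/C)[C@H]1CCC(C)(OC)OO1 | intermediate
23 | {[(3S,4S)-4-methylidene-5-oxo-2-... lactone]methyl}zinc bromide, the alkylzinc bromide of 12 | C=C1C(=O)O[C@@H](/C=C(\C)CC/C=C\C[Si](C)(C)C)[C@H]1C[Zn]Br | intermediate
24 | (4S,5S)-4-{(2Z)-3-[(6R)-3-methoxy-3-methyl-1,2-dioxan-6-yl]but-2-en-1-yl}-3-methylidene-5-[(1E,5Z)-2-methyl-7-(trimethylsilyl)hepta-1,5-dien-1-yl]oxolan-2-one (ketal epimers) | C=C1C(=O)O[C@@H](/C=C(\C)CC/C=C\C[Si](C)(C)C)[C@H]1C/C=C(/C)[C@H]2CCC(C)(OC)OO2 | intermediate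
25 | (1S,2S,3E,7R,8S,11R,12Z)-7-ethenyl-8,11-epidioxycembra-3,12,15(17)-trien-16,2-olide | C=C1C(=O)O[C@H]2/C=C(\C)CC[C@H](C=C)[C@]3(C)CC[C@@H](OO3)/C(C)=C\C[C@@H]12 | intermediate
26 | (1S,2S,3E,7S,8S,11R,12Z)-7-acetyl-8,11-epidioxycembra-3,12,15(17)-trien-16,2-olide | C=C1C(=O)O[C@H]2/C=C(\C)CC[C@H](C(C)=O)[C@]3(C)CC[C@@H](OO3)/C(C)=C\C[C@@H]12 | intermediate
27 | CNP0238885.10, (1S,2S,3E,7S,8S,11R,12Z)-7-acetoxy-8,11-epidioxycembra-3,12,15(17)-trien-16,2-olide | C=C1C(=O)O[C@H]2/C=C(\C)CC[C@H](OC(C)=O)[C@]3(C)CC[C@@H](OO3)/C(C)=C\C[C@@H]12 | target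

**Step count**
Total: 17 steps. Longest linear sequence: 10 steps (1, 2, 3, 4, 7, 8, 14, 15, 16, 17).

**Steps most likely to fail**

Step 15 (labelled step). The ring closure may be too slow, so that oligomerisation or protodesilylation of the allylsilane wins, or the face selection at C7 may be poor. Fallback with known chemistry, setting out from 22 and 12: the C7–C8 bond is made in its precedented intermolecular form (Me3SiOTf, CH2Cl2, −78 °C) to give the acyclic C7–C8 adduct F1. C8 should again arise from axial attack; the C7 epimers are separated. Zinc insertion into the primary bromide gives its alkylzinc bromide F2, and an intramolecular Negishi coupling with the (Z)-iodoalkene under high dilution (Pd2(dba)3, tri(2-furyl)phosphine) closes the ring at C13–C14. The route is rejoined at 25.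

Step 13. Ozone may oxidise the iodoalkene competitively, the hydroperoxy ketal may decompose before it closes, or the mesylate may be eliminated by the strong base. Fallback setting out from 20: displacement with 2-methoxyprop-2-yl hydroperoxide (CsOH, DMF, 0 °C, inversion) gives the perketal-protected allylic peroxide F3. Lemieux–Johnson cleavage (OsO4 cat., NaIO4, 2,6-lutidine, dioxane/H2O) of the 1,1-disubstituted alkene gives the methyl ketone F4. PPTS in MeOH then removes the perketal; the freed hydroperoxide closes onto the ketone and the peroxyhemiketal is methylated in the same flask. The route is rejoined at 22.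

Step 7. Facial control by the chromium catalyst may be insufficient with this γ-(silyloxymethyl) reagent, or the silyloxy group may be lost by β-elimination from the allylchromium. Fallback setting out from 5 and 9: an indium-mediated Barbier allylation (In, THF/H2O, rt, syn-selective) gives the racemic syn-hydroxy ester F5, which is lactonised (PPTS, CH2Cl2) to racemic 11. Preparative HPLC on a chiral stationary phase removes the mirror-image lactone F6. The route is rejoined at 11.

**Further compounds**
F1 | step 15 | (4S,5S)-4-(bromomethyl)-5-[(1E,5R)-5-{(3S,6R)-6-[(1Z)-1-iodoprop-1-en-2-yl]-3-methyl-1,2-dioxan-3-yl}-2-methylhepta-1,6-dien-1-yl]-3-methylideneoxolan-2-one | C=C1C(=O)O[C@@H](/C=C(\C)CC[C@H](C=C)[C@]2(C)CC[C@@H](OO2)/C(C)=C\I)[C@H]1CBr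
F2 | step 15 | alkylzinc bromide of F1 | C=C1C(=O)O[C@@H](/C=C(\C)CC[C@H](C=C)[C@]2(C)CC[C@@H](OO2)/C(C)=C\I)[C@H]1C[Zn]Br
F3 | step 13 | (1Z,3R)-1-iodo-3-[(2-methoxypropan-2-yl)peroxy]-2,6-dimethylhepta-1,6-diene | I/C=C(/C)[C@H](OOC(C)(C)OC)CCC(C)=C
F4 | step 13 | (5R,6Z)-7-iodo-5-[(2-methoxypropan-2-yl)peroxy]-6-methylhept-6-en-2-one | I/C=C(/C)[C@H](OOC(C)(C)OC)CCC(C)=O
F5 | step 7 | racemic methyl (3R*,4S*,5E,9Z)-3-{[(tert-butyldimethylsilyl)oxy]methyl}-4-hydroxy-6-methyl-2-methylidene-11-(trimethylsilyl)undeca-5,9-dienoate (one enantiomer drawn) | C=C(C(=O)OC)[C@H](CO[Si](C)(C)C(C)(C)C)[C@@H](O)/C=C(\C)CC/C=C\C[Si](C)(C)C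
F6 | step 7 | (4S,5R)-enantiomer of 11 | C=C1C(=O)O[C@H](/C=C(\C)CC/C=C\C[Si](C)(C)C)[C@@H]1CO[Si](C)(C)C(C)(C)C
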